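A small charge, c(enzyme) = 10 µM against c(substrate) = 0.050 M, has to turn the substrate into target while target drains into the isomer of the product, and the peak of target is the balance of that race.

| flask | substrate | enzyme | remark | time |
|---|---|---|---|---|
| Sunday's | 0.050 M | 10 µM | the very flask that is asked about, followed so far |  |
| Monday's | 0.050 M | 5 µM | run made earlier |  |
| flask | 0.050 M | 10 µM |  | 15 d |

| run | time / d | target / % | substrate / % |
|---|---|---|---|
| Sunday's | 0.125 | 30 | 68 |
| Sunday's | 0.250 | 54 | 43 |
| Sunday's | 0.417 | 79 | 18 |
| Sunday's | 0.833 | 77 | 3 |
| Sunday's | 1.25 | 62 | 2 |
| Sunday's | 2.50 | 37 | 0 |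
| Sunday's | 5.00 | 20 | 0 |
| Monday's | 0.125 | 14 | 85 |
| Monday's | 0.250 | 28 | 71 |
| Monday's | 0.625 | 51 | 41 |
| Monday's | 1.25 | 62 | 15 |
| Monday's | 2.50 | 46 | 2 |
| Monday's | 5.00 | 24 | 0 |
| Monday's | 10.0 | 15 | 0 |

(scatter of a reading: 1.5 percentage points)

1. when, up to 15 d, the flask holds most target
2. the amount of target, in percent of the substrate charged, at that time

- what was read earlier has a scatter of 1.5 percentage points, one standard deviation
- candidate steps: substrate + enzyme -> target + enzyme; target <-> isomer of the product; enzyme -> spent catalyst

In the first instants of Sunday's run, which is the asked flask followed so far, substrate loses 32.0% by 0.125 d and target reads 30%, so within the scatter the reacted substrate is still target. Monday's run, with the same substrate and half the enzyme, loses 15.0% in that time and then 14.0% in the next equal interval, so over these first readings the feed follows the enzyme and reads close to zero order in substrate. At the end of the filling, with substrate at 3% in Sunday's run, target falls from 77% at 0.833 d to 37% by 2.50 d, which reads as a loss constant of 0.440 d⁻¹.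

The middle is reckoned by replacing the rising target with its mean, half the charge, over the filling time, which gives the leak share: loss constant times filling time, halved. Sunday's mean feed up to 0.417 d gives a filling time of 0.509 d, so the leak share is 11.2% and this reckoning puts the peak near 88.8%. On Monday's run the same rule, with the same loss constant and that run's mean feed up to 1.25 d, gives 67.7%, so on that run the reckoned peak stands above the highest reading of 62%.

The forecast says 80% at 0.55 d, lower than this reckoning, on the ground that “The peak falls where substrate feed equals target loss”.

The flask peaks at 0.561 d with 84.3%, within the forecast's margins.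

    substrate + enzyme → target + enzyme, rate k1*[substrate]*[enzyme]/(1 + ([substrate]/Km1)) (2.30 mM, k = 71.0 M⁻¹ s⁻¹)
    target ⇌ isomer of the product (K = 5.70, k = 5.50 × 10⁻⁶ s⁻¹)
    enzyme → spent catalyst (k = 1.30 × 10⁻⁵ s⁻¹)

At that peak the flask holds 14.1% isomer of the product against the leak share of 11.2%, with 1.61% substrate still there. The neighbouring flask charged with 0.013 M of substrate has a quarter of the substrate charge on the same enzyme, so, if its mean feed is taken as the same, its leak share is 2.91% and its reckoned peak 97.1%, and that flask reaches 93.6% of its own substrate charge.

(Readings and results were computed with made-up constants, and the scatter is random.)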